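**Retrosynthetic overview**
- The strategy rests on ring C (C8, C9, C11–C14): it is a 4-hydroperoxy-2,5-cyclohexadienone, that is, a phenol oxygenated at its para carbon C8. C9 and C8 map onto the carbonyl and α-CH2 of a ring-B cyclohexanone that already carries C5 (isopropenyl) and quaternary C10; C11–C14 map onto a four-carbon enone whose β-carbon C14 carries the masked vinyl group.
- 24 ⇐ vinyl phenol 23 (singlet oxygen at C8) ⇐ hydroxy aldehyde 22 (Wittig) ⇐ bicyclic enone acetal 17 (dehydrogenation, acetal hydrolysis).
- 17 ⇐ Robinson annulation (C8–C14 Michael bond, C9=C11 aldol condensation) of ring-B ketone 8, used as silyl enol ether 9, with enone acetal 14. Ring C is the only ring formed, on a preformed ring B.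
- 8 ⇐ imine-mediated Michael addition of methyl acrylate ⇐ copper-catalysed asymmetric conjugate addition of isopropenylmagnesium bromide to 2-methylcyclohexenone; 14 ⇐ Wittig reaction of 2,2-dimethoxyacetaldehyde.

Key step: step 6

Remark: atom labels follow cleistanthane numbering (ring B = C5–C10, ring C = C8, C9, C11–C14; C5 bears isopropenyl, C10 bears CH3 and the CH2CH2CO2Me arm); β is the face of the C10 methyl group.

**Step 1**
Reactants: 1 2-methylcyclohex-2-en-1-one; 2 isopropenylmagnesium bromide
Product: 4 (3S)-2-methyl-3-(prop-1-en-2-yl)cyclohexan-1-one (C2 epimer mixture), via bromomagnesium enolate 3 (not isolated)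
Conditions: Cu(OTf)2 (5 mol %), chiral imidazolinium salt as NHC precursor (6 mol %), Et2O, −30 °C; then sat. aq. NH4Cl
Reagents that add atoms: none
Why: Copper–NHC-catalysed enantioselective conjugate addition of a Grignard reagent to an α-substituted cyclic enone, in which the ligand antipode (fixed in a trial run) directs isopropenyl to the enone face that gives 3S (the future C5), while C2 is left as an inconsequential epimer mixture because it is re-planarised in step 2.

**Step 2**
Reactants: 4 (3S)-2-methyl-3-(prop-1-en-2-yl)cyclohexan-1-one; 5 methyl acrylate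
Product: 8 methyl 3-[(1R,6R)-1-methyl-2-oxo-6-(prop-1-en-2-yl)cyclohexyl]propanoate, via N-benzyl ketimine 6 (not isolated), via N-benzyl imine of the keto ester 7 (not isolated)
Conditions: BnNH2 (1.1 equiv), cat. p-TsOH, toluene, reflux (Dean–Stark); then methyl acrylate (3 equiv), THF, 60 °C; then 20% aq. AcOH, rt
Reagents that add atoms: water, O
Why: Michael addition through the more substituted secondary-enamine tautomer of a ketimine (aza-ene-type alkylation) is regiospecific for the methyl-bearing α-carbon, and the acrylate should enter anti to the neighbouring pseudoaxial isopropenyl group, which sets quaternary C10 with the methyl cis and the ester arm trans to isopropenyl.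

**Step 3**
Reactants: 8 methyl 3-[(1R,6R)-1-methyl-2-oxo-6-(prop-1-en-2-yl)cyclohexyl]propanoate
Product: 9 methyl 3-[(1R,6R)-1-methyl-6-(prop-1-en-2-yl)-2-(trimethylsilyloxy)cyclohex-2-en-1-yl]propanoate
Conditions: TMSOTf (1.2 equiv), Et3N (1.5 equiv), CH2Cl2, 0 °C; pentane, cold aq. NaHCO3 wash; used crude
Reagents that add atoms: trimethylsilyl trifluoromethanesulfonate, C[Si](C)(C)OS(=O)(=O)C(F)(F)F
Why: Soft enolisation and O-silylation of a ketone can only give the C8=C9 enol ether because C10 is quaternary, and the ester is not silylated under these mild conditions.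

**Step 4**
Reactants: 10 3-bromobutan-2-one
Product: 12 3-(triphenylphosphoranylidene)butan-2-one, via (3-oxobutan-2-yl)triphenylphosphonium bromide 11 (not isolated)
Conditions: PPh3, toluene, 80 °C; then 2 M aq. NaOH, CH2Cl2, rt
Reagents that add atoms: triphenylphosphine, c1ccc(cc1)P(c1ccccc1)c1ccccc1
Why: SN2 quaternisation of the phosphine by the α-bromo ketone followed by deprotonation of the acidic α-CH gives the keto-stabilised ylide.

**Step 5**
Reactants: 12 3-(triphenylphosphoranylidene)butan-2-one; 13 2,2-dimethoxyacetaldehyde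
Product: 14 (E)-5,5-dimethoxy-3-methylpent-3-en-2-one
Conditions: CH2Cl2 (aldehyde added as its 60% aqueous solution), 40 °C
Reagents that add atoms: none
Why: Wittig olefination of an electrophilic aldehyde with a stabilised α-methyl keto ylide should give the E-alkene (acetyl trans to the acetal carbon) under thermodynamic control of the oxaphosphetane.

**Step 6**
Reactants: 9 methyl 3-[(1R,6R)-1-methyl-6-(prop-1-en-2-yl)-2-(trimethylsilyloxy)cyclohex-2-en-1-yl]propanoate; 14 (E)-5,5-dimethoxy-3-methylpent-3-en-2-one
Product: 17 methyl 3-[(1R,2R)-5-(dimethoxymethyl)-1,6-dimethyl-7-oxo-2-(prop-1-en-2-yl)-1,2,3,4,4a,5,6,7-octahydronaphthalen-1-yl]propanoate (bicyclic enone acetal; drawn as the all-equatorial 8β-H/13α-CH3/14β-CH(OMe)2 isomer; C8/C13/C14 epimers carried along), via 1,5-diketone Michael adduct 15 (not isolated), via aldol ketol 16 (not isolated)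
Conditions: 14 (1.2 equiv) pre-complexed with TiCl4 (1.1 equiv), CH2Cl2, −78 °C, then 9; sat. aq. NaHCO3 quench at −78 °C; crude 15, NaOMe (0.3 equiv), MeOH, rt to 50 °C
Reagents that add atoms: none
Why: This is a Robinson annulation in its Mukaiyama–Michael/aldol-condensation form: TiCl4 bound to the enone carbonyl of 14 makes C14 electrophilic, C8 of enol ether 9 adds to it (C8–C14) to give diketone 15 after the quench, and methoxide then enolises the methyl ketone at C11, which adds to the C9 carbonyl before ketol 16 dehydrates by E1cB to the conjugated C9=C11 enone. Ring C is closed by a 6-(enolendo)-exo-trig aldol addition, the only closure open to 15 apart from four-membered alternatives. C8, C13 and C14 are formed without external control; C8 and C13 are epimerisable under the methoxide conditions and should settle with all three ring-C substituents equatorial, and all three centres are erased in step 7, whereas C5 and C10 are not enolisable and stay fixed. Regiochemistry is dictated by the substrate, since C10 is quaternary and only C8 can act as donor, and by Michael polarity, which places the acetal-bearing carbon next to C8. The step needs chemoselectivity for conjugate addition over ionisation of the dimethyl acetal and over Claisen attack on the ester arm: the acetal is deactivated as a vinylogous α-keto acetal, the Lewis acid is pre-complexed 1:1 with the enone at −78 °C and quenched under basic conditions, the donor is a neutral silyl enol ether and not a free enolate, and NaOMe in MeOH matches the methyl ester.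

**Step 7**
Reactants: 17 bicyclic enone acetal
Product: 22 methyl 3-[(1R,2R)-5-formyl-7-hydroxy-1,6-dimethyl-2-(prop-1-en-2-yl)-1,2,3,4-tetrahydronaphthalen-1-yl]propanoate, via lithium dienolate 18 (not isolated), via C13 sulfilimine adduct 19 (not isolated), via cross-conjugated dienone 20 (not isolated), via phenol dimethyl acetal 21 (not isolated)
Conditions: LDA (1.1 equiv), THF, −78 °C; N-tert-butylbenzenesulfinimidoyl chloride (1.2 equiv), −78 °C; then 1 M aq. HCl/THF, rt
Reagents that add atoms: water, O
Why: Kinetic α′-deprotonation of the enone at C13 (more acidic than the ester α-CH2) followed by Mukaiyama dehydrogenation (S-attack of the enolate, syn-elimination of the sulfilimine) introduces the C13=C14 double bond, the resulting dienone carries H at C8 and tautomerises to the phenol, and the acidic work-up hydrolyses the now benzylic dimethyl acetal to the aldehyde.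

**Step 8**
Reactants: 22 hydroxy aldehyde
Product: 23 methyl 3-[(1R,2R)-5-ethenyl-7-hydroxy-1,6-dimethyl-2-(prop-1-en-2-yl)-1,2,3,4-tetrahydronaphthalen-1-yl]propanoate
Conditions: Ph3PCH3Br (3.0 equiv), KOt-Bu (2.9 equiv), THF, 0 °C to rt
Reagents that add atoms: methyltriphenylphosphonium bromide, C[P+](c1ccccc1)(c1ccccc1)c1ccccc1.[Br-]
Why: Wittig methylenation with excess non-stabilised ylide (one equivalent is consumed by the phenol) converts the aryl aldehyde into the vinyl group without attacking the methyl ester at this temperature and without touching a stereocentre.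

**Step 9**
Reactants: 23 vinyl phenol
Product: 24 trigonochinene C, methyl 3-[(1R,2R,4aR)-5-ethenyl-4a-hydroperoxy-1,6-dimethyl-7-oxo-2-(prop-1-en-2-yl)-1,2,3,4,4a,7-hexahydronaphthalen-1-yl]propanoate
Conditions: O2 (1 atm), rose bengal (2 mol %), MeOH, white LEDs, −20 °C; chromatography
Reagents that add atoms: dioxygen, O=O
Why: Dye-sensitised singlet-oxygen oxidation of a para-alkylphenol gives the 4-hydroperoxy-2,5-cyclohexadienone by attack at C8 (para to OH), which should outpace ene reaction at the 1,1-disubstituted isopropenyl group; C8 is set by approach of O2 anti to the pseudoaxial C10 substituent, and the ring-B half-chair with the ester arm and isopropenyl trans-diaxial exposes the β face needed here, so the 8β-hydroperoxide should form together with its C8 epimer and be isolated by chromatography.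

**Compound list**
1 | 2-methylcyclohex-2-en-1-one | CC1=CCCCC1=O | starting material
2 | isopropenylmagnesium bromide | CC(=C)[Mg]Br | starting material
3 | bromomagnesium enolate of 4 (C1=C2 enolate) | Br[Mg]OC1=C(C)[C@@H](C(C)=C)CCC1 | intermediate
4 | (3S)-2-methyl-3-(prop-1-en-2-yl)cyclohexan-1-one (C2 epimer mixture) | O=C1CCC[C@H](C(=C)C)C1C | intermediate
5 | methyl acrylate | C=CC(=O)OC | starting material
6 | N-benzyl ketimine of 4 | C(N=C1CCC[C@H](C(=C)C)C1C)c1ccccc1 | intermediate
7 | N-benzyl ketimine of keto ester 8 | C(N=C1CCC[C@H](C(=C)C)[C@@]1(C)CCC(=O)OC)c1ccccc1 | intermediate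
8 | methyl 3-[(1R,6R)-1-methyl-2-oxo-6-(prop-1-en-2-yl)cyclohexyl]propanoate (methyl cis, ester arm trans to isopropenyl) | O=C1CCC[C@H](C(=C)C)[C@@]1(C)CCC(=O)OC | intermediate
9 | methyl 3-[(1R,6R)-1-methyl-6-(prop-1-en-2-yl)-2-(trimethylsilyloxy)cyclohex-2-en-1-yl]propanoate | C[Si](C)(C)OC1=CCC[C@H](C(=C)C)[C@@]1(C)CCC(=O)OC | intermediate
10 | 3-bromobutan-2-one | CC(=O)C(C)Br | starting material
11 | (3-oxobutan-2-yl)triphenylphosphonium bromide | CC(=O)C(C)[P+](c1ccccc1)(c1ccccc1)c1ccccc1.[Br-] | intermediate
12 | 3-(triphenylphosphoranylidene)butan-2-one | CC(=O)C(C)=P(c1ccccc1)(c1ccccc1)c1ccccc1 | intermediate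
13 | 2,2-dimethoxyacetaldehyde | COC(OC)C=O | starting material
14 | (E)-5,5-dimethoxy-3-methylpent-3-en-2-one | CC(=O)/C(C)=C/C(OC)OC | intermediate
15 | 1,5-diketone Michael adduct (C8–C14 bond formed; C8/C13/C14 epimers) | O=C1C(C(C(OC)OC)C(C)C(C)=O)CC[C@H](C(=C)C)[C@@]1(C)CCC(=O)OC | intermediate
16 | aldol ketol (C9–OH, C9–C11 bond formed; epimer mixture) | COC(OC)C1C(C)C(=O)CC2(O)C1CC[C@H](C(=C)C)[C@@]2(C)CCC(=O)OC | intermediate
17 | bicyclic enone acetal (8β-H, 13α-CH3, 14β-CH(OMe)2 drawn) | COC(OC)[C@H]1[C@H](C)C(=O)C=C2[C@@H]1CC[C@H](C(=C)C)[C@@]2(C)CCC(=O)OC | intermediate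
18 | lithium C12–O dienolate of 17 (C12=C13) | COC(OC)C1C(C)=C(O[Li])C=C2C1CC[C@H](C(=C)C)[C@@]2(C)CCC(=O)OC | intermediate
19 | C13 (N-tert-butyl-S-phenylsulfilimidoyl) adduct of 17 | COC(OC)C1C(C)(S(=NC(C)(C)C)c3ccccc3)C(=O)C=C2C1CC[C@H](C(=C)C)[C@@]2(C)CCC(=O)OC | intermediate
20 | cross-conjugated dienone (keto tautomer of 21, H at C8) | COC(OC)C1=C(C)C(=O)C=C2C1CC[C@H](C(=C)C)[C@@]2(C)CCC(=O)OC | intermediate
21 | phenol dimethyl acetal | COC(OC)c1c(C)c(O)cc2c1CC[C@H](C(=C)C)[C@@]2(C)CCC(=O)OC | intermediate
22 | methyl 3-[(1R,2R)-5-formyl-7-hydroxy-1,6-dimethyl-2-(prop-1-en-2-yl)-1,2,3,4-tetrahydronaphthalen-1-yl]propanoate | O=Cc1c(C)c(O)cc2c1CC[C@H](C(=C)C)[C@@]2(C)CCC(=O)OC | intermediate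
23 | methyl 3-[(1R,2R)-5-ethenyl-7-hydroxy-1,6-dimethyl-2-(prop-1-en-2-yl)-1,2,3,4-tetrahydronaphthalen-1-yl]propanoate | C=Cc1c(C)c(O)cc2c1CC[C@H](C(=C)C)[C@@]2(C)CCC(=O)OC | intermediate
24 | trigonochinene C (8β-OOH, cis to the C10 methyl) | C=CC1=C(C)C(=O)C=C2[C@]1(OO)CC[C@H](C(=C)C)[C@@]2(C)CCC(=O)OC | target

**Step count**
Total: 9 steps. Longest linear sequence: 7 steps (1, 2, 3, 6, 7, 8, 9); steps 4 and 5 form the short branch to 14.

**Steps most likely to fail**

Step 6. The Lewis acid may ionise the dimethyl acetal, so that the enol ether is consumed at the acetal carbon instead of at C14, or addition to the trisubstituted enone may stall under conditions mild enough to spare the acetal. The fallback sets out from 9 and 12 and comes back at 17; it carries the future aldehyde carbon one oxidation level lower through the annulation. Ylide 12 and commercial (tert-butyldimethylsilyloxy)acetaldehyde give (E)-5-(tert-butyldimethylsilyloxy)-3-methylpent-3-en-2-one F1, which tolerates excess TiCl4 and higher temperature. Mukaiyama–Michael addition of 9 then gives the silyloxy 1,5-diketone F2, and NaOMe/MeOH closes it through the silyloxy ketol F3 to the silyloxymethyl bicyclic enone F4. TBAF/AcOH frees the primary alcohol F5, Dess–Martin periodinane gives the keto aldehyde F6, and HC(OMe)3/MeOH/PPTS acetalises the aldehyde selectively to return 17.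

Step 9. Facial selectivity of oxygen delivery to C8 may be poor, because both ring-B half-chairs are accessible and each shields one face, and ene oxygenation of the isopropenyl group may compete. The fallback sets out from 23 and comes back at 23; it replaces reliance on kinetic facial control by separation and recycling. After chromatographic separation of 24, the C8 epimer of 24 F7 is treated with Zn/AcOH, which reduces the hydroperoxide and rearomatises the resulting quinol, so that phenol 23 is recovered and oxygenated again.

Step 1. Enantioselectivity may be low in the copper-catalysed transfer of an alkenyl Grignard reagent. The fallback sets out from 1 and 2 and comes back at 8; it uses resolution in place of asymmetric catalysis. Ligand-free CuI-catalysed addition gives 3 and 4 as racemates, that is, together with the enolate antipode F8 and the ketone antipode F9. Step 2 run unchanged carries the ketimine antipode F10 and the adduct-imine antipode F11 through to racemic keto ester, 8 plus the keto ester antipode F12. Preparative chromatography on a chiral stationary phase (SFC) then returns enantiopure 8.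

**Further compounds**
F1 | step 6 | (E)-5-(tert-butyldimethylsilyloxy)-3-methylpent-3-en-2-one | CC(=O)/C(C)=C/CO[Si](C)(C)C(C)(C)C
F2 | step 6 | silyloxy 1,5-diketone (C14–CH2OTBS analogue of 15) | O=C1C(C(CO[Si](C)(C)C(C)(C)C)C(C)C(C)=O)CC[C@H](C(=C)C)[C@@]1(C)CCC(=O)OC
F3 | step 6 | silyloxy ketol (C14–CH2OTBS analogue of 16) | CC(C)(C)[Si](C)(C)OCC1C(C)C(=O)CC2(O)C1CC[C@H](C(=C)C)[C@@]2(C)CCC(=O)OC
F4 | step 6 | silyloxymethyl bicyclic enone | CC(C)(C)[Si](C)(C)OCC1C(C)C(=O)C=C2C1CC[C@H](C(=C)C)[C@@]2(C)CCC(=O)OC
F5 | step 6 | hydroxymethyl bicyclic enone | OCC1C(C)C(=O)C=C2C1CC[C@H](C(=C)C)[C@@]2(C)CCC(=O)OC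
F6 | step 6 | bicyclic enone C14-carbaldehyde | O=CC1C(C)C(=O)C=C2C1CC[C@H](C(=C)C)[C@@]2(C)CCC(=O)OC
F7 | step 9 | C8 epimer of 24 (8α-OOH) | C=CC1=C(C)C(=O)C=C2[C@@]1(OO)CC[C@H](C(=C)C)[C@@]2(C)CCC(=O)OC
F8 | step 1 | antipode of enolate 3 | Br[Mg]OC1=C(C)[C@H](C(C)=C)CCC1
F9 | step 1 | antipode of ketone 4 | O=C1CCC[C@@H](C(=C)C)C1C
F10 | step 1 | antipode of ketimine 6 | C(N=C1CCC[C@@H](C(=C)C)C1C)c1ccccc1
F11 | step 1 | antipode of adduct imine 7 | C(N=C1CCC[C@@H](C(=C)C)[C@]1(C)CCC(=O)OC)c1ccccc1
F12 | step 1 | antipode of keto ester 8 | O=C1CCC[C@@H](C(=C)C)[C@]1(C)CCC(=O)OC
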